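The vessel on the bench is closed, stirred and held under gas, and it was charged with substrate at 0.11 M; whoever takes over reads it at 12 h.

common to all: gas phase 3.7 mM (held)

| charge | substrate | remark | time |
|---|---|---|---|
| south | 0.055 M | run made earlier |  |
| north | 0.22 M | run made earlier |  |
| flask | 0.11 M |  | 12 h |

- south (time / h: target / %, crystals / %): 1.33: 11, 3; 3.00: 27, 16; 4.00: 30, 23; 6.00: 36, 28; 8.00: 43, 32; 10.0: 44, 32
- north (time / h: target / %, crystals / %): 0.833: 8, 9; 1.33: 17, 14; 2.00: 27, 23; 2.50: 32, 27; 4.00: 44, 41; 6.00: 56, 54; 10.0: 68, 67

(standard deviation of a reading: 1.5 percentage points)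

- target and crystals together at 12 h, in percent of the substrate charged
- concentration of dissolved gas in solution at 12 h, in percent of saturation

- amounts and yields of target count crystals too
- given per volume of solution although it is solid: crystals
- what was read earlier has a scatter of 1.5 percentage points, one standard deviation
- at the start none of the gas phase is in solution

At 10.0 h the south run shows 44% and the north run 68%. I assume the logarithm of the remaining substrate falls on a straight line of slope k (pseudo-first-order), the same in both runs. I also assume target is lost at one steady rate L in both, so a smaller charge c pays more percent. The yield at time t is then the share of substrate consumed minus Lt/c. The gap between the runs gives 1.76 mM h⁻¹ for L, the steady loss of target per hour, the leak. The north reading then gives k = 0.143 h⁻¹.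

For this flask I reckon a leak cost of 19.2% and a yield of 62.8%. Please leave the gas as it is: k and L were read at 3.7 mM.

The forecast gives 60%, lower than mine, and 93% for the gas, “a rough figure since kLa is only a bound”.

This flask gives 61.9% and 98.5%. At 12.0 h it holds 22.8% of over-reacted product, against my leak cost of 19.2%.

    gas phase ⇌ dissolved gas, rate k1*(csat - [dissolved gas]) (kL = 209 h⁻¹)
    substrate + dissolved gas → target (k = 45.0 L mol⁻¹ h⁻¹)
    dissolved gas + target → over-reacted product (k = 118 L mol⁻¹ h⁻¹)
    crystals ⇌ target, rate k4*(cs4 - [target]) while solid is left; crystals form when [target] > cs4 (solubility = 4.90 mM, k = 92.0 h⁻¹)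
    target ⇌ isomer of the product (K = 0.244, k = 0.836 h⁻¹)
    2 dissolved gas → self-condensation product (k = 251 L mol⁻¹ h⁻¹)

Read at 8.0 h, the neighbour flask, which has the same charge, should pay 12.8% to the leak and yield 55.3%. It gives 56.5%, with 15.1% of over-reacted product.

(The data are calculated with made-up constants; scatter was added.)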